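- The ratio f of the L charged in the flask to that in the midnight run was 0.667, and I used it to bracket H, the height of the Z peak in mM, which is the peak percent times the E charged.

common to all: E 32 mM

| charge | L | remark | time |
|---|---|---|---|
| midnight | 72 mM | run made earlier |  |
| flask | 48.0 mM |  | 25 h |

midnight run (percent of the E charged)

| time / h | Z / % |
|---|---|
| 0.417 | 0.3 |
| 0.667 | 0.6 |
| 1.00 | 0.6 |
| 1.33 | 1.2 |
| 2.00 | 3.1 |
| 3.00 | 5.4 |
| 5.00 | 8.6 |

(scatter of a reading: 0.3 percentage points)

- when, up to 25 h, the flask holds most Z
- the amount of Z, in percent of the E charged, at that time
- the first time at which Z reaches 5.2%, in the same percent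

- given per volume of solution although it is solid: E, L
- at the start none of L is in solution
- at the start none of E is in solution

- For the bound from below I took the proportional case, in which Z scales with f, so the last midnight reading, 8.6%, gave 1.83 mM, or 5.73% of the E charged.
- For the bound from above I took as zero of the scale a flask in which the L charge changes nothing, and I extended the slowing of the midnight readings as an exponential approach; their last slopes gave a time constant of 4.13 h, a reading with its scatter, and so a ceiling height 4.36 mM, or 13.6%.
- I could tighten this no further by hand, and I added one assumption of my own: E starts wholly solid, and H does not depend on the E charged while solid E stands.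
- The forecast gave 11% at 11 h, less than my ceiling and more than my floor, with the asked level at 3.4 h, and added “The peak is poorly constrained”.
- The flask gave 10.4% at 7.05 h and reached the level at 3.14 h, so its H was 3.32 mM, less than the ceiling and more than the floor.

    L ⇌ Q, rate k1*(cs1 - [Q]) while solid is left; crystals form when [Q] > cs1 (solubility = 23.0 mM, k = 4.90 /h)
    Q → G (k = 0.180 /h)
    J + Q → Z (k = 12.0 /M/h)
    Z ⇌ X (K = 11.0, k = 0.410 /h)
    E ⇌ J, rate k5*(cs5 - [J]) while solid is left; crystals form when [J] > cs5 (solubility = 19.0 mM, k = 0.150 /h)

- For the neighbour flask charged with 54 mM of E, the bracket became 3.39% to 8.07% of that charge, and the H of the flask, carried over unchanged, came to 6.14% of it; that neighbour gave 6.14%, an H of 3.32 mM, and with 0.889 equiv of L to E, L being the limiting reagent, it held 0% of its L charge as solid and 42.7% of its E at 25.0 h.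

The earlier runs and the new flask stem from a simulated flask for substances that don't exist; scatter was added.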